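The earlier runs and the new flask stem from a simulated flask on assumed constants, and the scatter is random.

the same everywhere: starting material 10 mM
- north-west: enzyme 0.0059 mol%; run made earlier
- north: enzyme 0.013 mol%; run made earlier
- flask: enzyme 0.0088 mol%

- north-west (time / min: product / %, starting material / %): 0.200: 4.6, 96.3; 0.500: 9.5, 90.7; 1.00: 19.5, 82.6; 1.50: 28.6, 71.4; 2.00: 38.7, 62.7; 3.00: 56.5, 42.9; 4.00: 75.8, 23.0
- north (time / min: product / %, starting material / %): 0.200: 5.2, 93.4; 0.500: 15.7, 84.7; 1.00: 33.9, 68.6; 1.50: 51.1, 51.1; 2.00: 65.2, 36.0; 3.00: 90.2, 8.5; 4.00: 100.5, 0.4

(standard deviation of a reading: 1 percentage point)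

- factor on the rate of making product when 10% of the starting material are converted if enzyme is charged twice over
- factor on the rate when 10% of the starting material are converted if enzyme is charged at 0.08 mol% instead



1. [starting material] needs no care: it is 10 mM in both runs and the flask, so it cancels from the ratios.

2. The loadings enter through the logarithm of their ratio, 2.20.

3. The product readings come next. I take those at 2.00 min: from 1.00 min to then, product grows by a factor of 1.98 in the north-west run and 1.92 in the north run, so these curves are close to straight. One scatter unit moves the result by 0.0327 on the north-west reading, more than the 0.0194 on the north reading.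

4. Now the number: 65.2% over 38.7% gives 0.660. This is the apparent order in enzyme, the log of the rate ratio over the log of the loading ratio.

5. Doubling the flask's enzyme then gives 1.58.

6. For 0.08 mol% I solve both ends. If enzyme pairs into an inactive form, the order sinks towards 0.5 at high loading. Order 0.5 gives 3.02; holding 0.660 gives 4.29. Joining them by their geometric mean, I commit to 3.60.

7. The forecast says 1.6 (1.5 to 1.75) and 4 (2.5 to 5.5), reading from initial slopes that “the apparent enzyme order is about 0.7”; its second factor stands above my 3.60.

The flask gives 1.55 and 3.71, both inside the forecast's ranges.

    2 enzyme ⇌ resting dimer, settled at all times (K = 1.40 × 10⁶ /M)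
    starting material + enzyme → product + enzyme, rate k2*[starting material]*[enzyme]/(1 + ([starting material]/Km2) + ([starting material]/Ksi2)^2) (1.10 mM, 7.80 mM, k = 1.20 × 10⁵ /M/s)

Put as orders, the flask's factors are 0.632 for doubling and 0.594 out to 0.08 mol%, both beneath the 0.660 read off the runs. The resting dimer, the resting state here, holds 53.4% of the flask's enzyme at 1.50 min. In the run of this flask without that pairing, the apparent order in enzyme at 10% conversion goes from 0.65 to 1.0.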